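**Retrosynthetic overview**

- The side chain is attached last by a C(sp3)–C(sp2) Negishi coupling between a primary iodide on the dioxane core and a (2E,4E)-dienyl iodide made from allylbenzene and methacrolein; ester hydrolysis then gives the acid.
- The core is cut in the key step into a cyclic peroxy ketal (a temporary 1,2-dioxane) and a mixed diorganozinc. The C5–C6 bond of the dioxane is made by alkylation of a cyclic peroxycarbenium ion; in the same flask the peroxide oxygen leaves its temporary acetal carbon and closes the final ring at C3 by oxa-Michael addition.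
- Enabling feature: the quaternary peroxide carbon C6 of the 1,2-dioxane carries two CH2–CH(CH3) arms of the same absolute sense, C5–C4 inside the ring and C1'–C2' of the side chain (a pseudo-C2-symmetric array about C6). Both arms therefore come from one enantiomer of methyl 3-hydroxy-2-methylpropanoate, and a six-membered peroxide ring built first on the side-chain arm (O–O, C6, C1', C2', with C3' as acetal carbon) can fix C6 before the O–O bridge is handed to the ring arm.
- Ring order: the temporary 1,2-dioxane first (ozonolysis in methanol, peroxy-hemiacetal closure), the final 1,2-dioxane second (key step). The temporary ring is opened in the same operation and its acetal carbon, released as an aldehyde, becomes C3' of the side chain.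

Key step: step 11

Remark: C3–C6 are the locants of the 1,2-dioxane of the target and C1'–C8' those of its octadienyl chain. The two acetal carbons of the temporary 1,2-dioxane form as epimer mixtures and are both erased in the key step, so they are written without configuration.

**Route**

Step 1
Reactants: 1 methyl (S)-3-hydroxy-2-methylpropanoate
Product: 2 methyl (R)-3-iodo-2-methylpropanoate
Conditions: PPh3, I2, imidazole, CH2Cl2, 0 °C → rt
Reagents that add atoms: iodine (II)
Why: Appel-type iodination of the primary alcohol runs by SN2 at the CH2 group and leaves the α-stereocentre untouched (the descriptor changes only through the priority rules).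

Step 2
Reactants: 2 methyl (R)-3-iodo-2-methylpropanoate; 3 2-bromopropene
Product: 5 methyl (S)-2,4-dimethylpent-4-enoate, via zinc homoenolate 4 (not isolated)
Conditions: Zn dust (activated with BrCH2CH2Br and TMSCl), THF, 35 °C; then 3, Pd(PPh3)4 (cat.), THF, rt
Reagents that add atoms: none
Why: Zinc insertion should give the configurationally stable β-zincio ester, which undergoes Negishi coupling with the vinyl bromide without involving the stereocentre.

Step 3
Reactants: 5 methyl (S)-2,4-dimethylpent-4-enoate
Product: 6 (S)-2,4-dimethylpent-4-enal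
Conditions: i-Bu2AlH (1.05 equiv), CH2Cl2, −78 °C; aq. sodium potassium tartrate
Reagents that add atoms: none
Why: Partial ester reduction stops at the aluminium hemiacetal at −78 °C and releases the aldehyde on work-up; the volatile, epimerizable aldehyde is kept cold and used at once as a solution.

Step 4
Reactants: 6 (S)-2,4-dimethylpent-4-enal
Product: 8 (4S)-6-methoxy-4,6-dimethyl-1,2-dioxan-3-ol, via methoxy hydroperoxide 7 (not isolated)
Conditions: O3, CH2Cl2/MeOH (4:1), NaHCO3, −78 °C; N2 purge, warm to 0 °C
Reagents that add atoms: ozone (O=[O+][O-]); methanol (CO)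
Why: Ozonolysis of the 1,1-disubstituted alkene (Criegee mechanism) should give the ketone O-oxide, which methanol traps as the α-methoxy hydroperoxide 7; this adds to the aldehyde in a 6-exo-trig closure to the cyclic peroxy-hemiacetal, the methyl stereocentre being untouched.

Step 5
Reactants: 8 (4S)-6-methoxy-4,6-dimethyl-1,2-dioxan-3-ol
Product: 9 tert-butyl{[(4S)-6-methoxy-4,6-dimethyl-1,2-dioxan-3-yl]oxy}dimethylsilane
Conditions: TBSCl, imidazole, DMF, 0 °C
Reagents that add atoms: tert-butyldimethylsilyl chloride (CC(C)(C)[Si](C)(C)Cl)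
Why: Silylation of the hemiacetal hydroxyl locks the temporary ring, makes the secondary acetal carbon the slower-ionizing site in step 11 and leaves it removable by fluoride.

Step 6
Reactants: 1 methyl (S)-3-hydroxy-2-methylpropanoate
Product: 10 methyl (S)-3-{[tert-butyl(dimethyl)silyl]oxy}-2-methylpropanoate
Conditions: TBSCl, imidazole, CH2Cl2, rt
Reagents that add atoms: tert-butyldimethylsilyl chloride (CC(C)(C)[Si](C)(C)Cl)
Why: Standard silyl protection of the primary alcohol.

Step 7
Reactants: 10 methyl (S)-3-{[tert-butyl(dimethyl)silyl]oxy}-2-methylpropanoate; 11 methyl 2-(triphenyl-λ5-phosphanylidene)acetate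
Product: 13 methyl (2E,4R)-5-{[tert-butyl(dimethyl)silyl]oxy}-4-methylpent-2-enoate, via silyloxy aldehyde 12 (not isolated)
Conditions: i-Bu2AlH, CH2Cl2, −78 °C; MeOH (quench); then 11, −78 °C → rt
Reagents that add atoms: none
Why: Partial reduction followed by Wittig olefination with the stabilized ylide in the same flask should give the (E)-enoate without isolating the epimerizable α-methyl aldehyde.

Step 8
Reactants: 13 methyl (2E,4R)-5-{[tert-butyl(dimethyl)silyl]oxy}-4-methylpent-2-enoate
Product: 14 methyl (2E,4R)-5-hydroxy-4-methylpent-2-enoate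
Conditions: camphorsulfonic acid (cat.), MeOH, 0 °C → rt
Reagents that add atoms: none
Why: Acid-catalysed methanolysis removes the primary silyl ether; the (E)-enoate can neither lactonize nor cyclize.

Step 9
Reactants: 14 methyl (2E,4R)-5-hydroxy-4-methylpent-2-enoate
Product: 15 methyl (2E,4R)-5-iodo-4-methylpent-2-enoate
Conditions: PPh3, I2, imidazole, CH2Cl2, 0 °C
Reagents that add atoms: iodine (II)
Why: Appel-type iodination at the primary carbon, remote from the stereocentre and the enoate.

Step 10
Reactants: 15 methyl (2E,4R)-5-iodo-4-methylpent-2-enoate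
Product: 17 [(2R,3E)-5-methoxy-2-methyl-5-oxopent-3-en-1-yl][(trimethylsilyl)methyl]zinc, via enoate alkylzinc iodide 16 (not isolated)
Conditions: Zn dust (activated with BrCH2CH2Br and TMSCl), THF, 35 °C; solution decanted from excess Zn; then Me3SiCH2Li (1.0 equiv, added slowly), −78 °C; THF removed in vacuum, toluene, LiI filtered off under Ar
Reagents that add atoms: zinc ([Zn]); (trimethylsilyl)methyllithium ([Li]C[Si](C)(C)C)
Why: Oxidative zinc insertion into the primary iodide tolerates the enoate, and lithium–zinc transmetalation of the alkylzinc iodide at −78 °C, faster than attack on the ester, should give the mixed diorganozinc in which trimethylsilylmethyl is a non-transferable ligand, so that one equivalent of the chiral alkyl group suffices and no iodide salt is carried into the peroxide chemistry of step 11.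

Step 11
Reactants: 9 tert-butyl{[(4S)-6-methoxy-4,6-dimethyl-1,2-dioxan-3-yl]oxy}dimethylsilane; 17 [(2R,3E)-5-methoxy-2-methyl-5-oxopent-3-en-1-yl][(trimethylsilyl)methyl]zinc
Product: 21 methyl 2-[(3R,4S,6S)-4,6-dimethyl-6-[(2S)-2-methyl-3-oxopropyl]-1,2-dioxan-3-yl]acetate, via peroxycarbenium triflate 18 (not isolated), via alkylated temporary dioxane 19 (not isolated), via hydroperoxy aldehyde 20 (not isolated)
Conditions: TMSOTf, CH2Cl2/toluene, −78 → −40 °C; AcOH, −78 °C; then Bu4NF, Et3N, CF3CH2OH, THF, −40 → 0 °C
Reagents that add atoms: none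
Why: Proposed new method: TMSOTf should ionize the tertiary methoxy ketal of 9 to the six-membered cyclic peroxycarbenium ion 18, to whose cationic carbon the mixed diorganozinc 17 transfers its primary alkyl group and not the trimethylsilylmethyl ligand (C5–C6 bond); the closest known reaction types are the TMSOTf-mediated alkylation of six-membered cyclic oxocarbenium ions by diorganozincs and the Lewis acid-mediated allylation and Mukaiyama-type alkylation of cyclic peroxy ketals through peroxycarbenium ions. The new quaternary centre C6 is controlled by the methyl-bearing stereocentre of the temporary ring: the half-chair of 18 carries that methyl pseudo-equatorially and the nucleophile enters along the axial, chair-forming trajectory, trans to it, because the other face would need a 1,3-diaxial contact with the methyl group or a twist-boat. After the remaining C–Zn bond is destroyed with acetic acid (so that no zinc alkyl is oxidized later), fluoride removes the silyl group from 19, the freed peroxy-hemiacetal opens reversibly to hydroperoxy aldehyde 20, and the hydroperoxide adds to the enoate in a 6-exo-trig oxa-Michael closure that forms the O–C3 bond and the 1,2-dioxane of the target. C3 is under thermodynamic control, since the conjugate addition is reversible in base, and should end trans to the C4 methyl with the acetate arm, the C4 methyl and the C6 chain all equatorial. The step needs ionization at the tertiary ketal in preference to the secondary silyl acetal and to the ring C–O bond, facial selectivity at the cation, and conjugate addition in preference to return to the hemiacetal; these should be secured by the tertiary versus secondary nature of the two acetal carbons and the higher basicity of the methoxy oxygen, by the equatorial methyl group of the temporary ring, and by the dialkyl peroxide being the thermodynamic sink while hemiacetal closure stays reversible. C4 and C2' are brought in unchanged from 17 and 9.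

Step 12
Reactants: 21 methyl 2-[(3R,4S,6S)-4,6-dimethyl-6-[(2S)-2-methyl-3-oxopropyl]-1,2-dioxan-3-yl]acetate
Product: 22 methyl 2-[(3R,4S,6R)-6-[(2S)-3-hydroxy-2-methylpropyl]-4,6-dimethyl-1,2-dioxan-3-yl]acetate
Conditions: NaBH4, MeOH, 0 °C (crude 21, at once)
Reagents that add atoms: none
Why: NaBH4 reduces the aldehyde chemoselectively, dialkyl peroxides and esters being inert at 0 °C, and immediate reduction secures the α-methyl stereocentre.

Step 13
Reactants: 22 methyl 2-[(3R,4S,6R)-6-[(2S)-3-hydroxy-2-methylpropyl]-4,6-dimethyl-1,2-dioxan-3-yl]acetate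
Product: 23 methyl 2-[(3R,4S,6S)-6-[(2S)-3-iodo-2-methylpropyl]-4,6-dimethyl-1,2-dioxan-3-yl]acetate
Conditions: PPh3, I2, imidazole, CH2Cl2, 0 °C (PPh3 and I2 premixed)
Reagents that add atoms: iodine (II)
Why: Appel-type iodination of the primary alcohol; the phosphine is consumed as its iodine adduct before the hindered dialkyl peroxide can be attacked.

Step 14
Reactants: 24 allylbenzene; 25 methacrolein
Product: 26 (2E)-2-methyl-4-phenylbut-2-enal
Conditions: second-generation Grubbs catalyst RuCl2(=CHPh)(PCy3)(H2IMes) (cat.), 25 in excess, CH2Cl2, 40 °C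
Reagents that add atoms: none
Why: Olefin cross-metathesis of a terminal alkene with methacrolein should give the trisubstituted enal as the thermodynamically favoured E isomer.

Step 15
Reactants: 26 (2E)-2-methyl-4-phenylbut-2-enal
Product: 27 [(2E)-5,5-dibromo-3-methylpenta-2,4-dien-1-yl]benzene
Conditions: CBr4, PPh3, CH2Cl2, 0 °C
Reagents that add atoms: tetrabromomethane (BrC(Br)(Br)Br)
Why: First stage of the Corey–Fuchs sequence (dibromomethylenation of the aldehyde), which leaves the existing alkene untouched.

Step 16
Reactants: 27 [(2E)-5,5-dibromo-3-methylpenta-2,4-dien-1-yl]benzene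
Product: 29 [(2E)-3-methylhex-2-en-4-yn-1-yl]benzene, via lithium acetylide 28 (not isolated)
Conditions: n-BuLi (2 equiv), THF, −78 °C; then MeI, −78 °C → rt
Reagents that add atoms: iodomethane (CI)
Why: Second stage of the Corey–Fuchs sequence: bromine–lithium exchange and Fritsch–Buttenberg–Wiechell rearrangement give the lithium acetylide, which is methylated in the flask; the low temperature favours exchange over deprotonation of the benzylic-allylic CH2.

Step 17
Reactants: 29 [(2E)-3-methylhex-2-en-4-yn-1-yl]benzene
Product: 31 [(2E,4E)-5-iodo-3-methylhexa-2,4-dien-1-yl]benzene, via alkenylzirconocene chloride 30 (not isolated)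
Conditions: Cp2Zr(H)Cl, THF, rt; then I2, 0 °C
Reagents that add atoms: iodine (II)
Why: syn-Hydrozirconation should place zirconium on the less hindered, methyl-bearing alkyne carbon, and iodinolysis with retention gives the (E)-alkenyl iodide with iodine trans to the dienyl chain.

Step 18
Reactants: 23 methyl 2-[(3R,4S,6S)-6-[(2S)-3-iodo-2-methylpropyl]-4,6-dimethyl-1,2-dioxan-3-yl]acetate; 31 [(2E,4E)-5-iodo-3-methylhexa-2,4-dien-1-yl]benzene
Product: 33 methyl 2-[(3R,4S,6R)-4,6-dimethyl-6-[(2R,4E,6E)-2,4,6-trimethyl-8-phenylocta-4,6-dien-1-yl]-1,2-dioxan-3-yl]acetate, via dioxane alkylzinc iodide 32 (not isolated)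
Conditions: Zn dust (I2-activated), DMF, rt; then 31, Pd2(dba)3 (cat.), P(o-tol)3 (cat.), DMF, rt
Reagents that add atoms: none
Why: Zinc insertion into the primary iodide and Negishi C(sp3)–C(sp2) coupling with retention of alkene geometry should install the diene at room temperature, conditions that saturated dialkyl peroxides and esters are expected to tolerate.

Step 19
Reactants: 33 methyl 2-[(3R,4S,6R)-4,6-dimethyl-6-[(2R,4E,6E)-2,4,6-trimethyl-8-phenylocta-4,6-dien-1-yl]-1,2-dioxan-3-yl]acetate
Product: 34 2-[(3R,4S,6R)-4,6-dimethyl-6-[(2R,4E,6E)-2,4,6-trimethyl-8-phenylocta-4,6-dien-1-yl]-1,2-dioxan-3-yl]acetic acid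
Conditions: LiOH, THF/H2O, 0 °C; then aq. HCl to pH 3
Reagents that add atoms: lithium hydroxide ([Li+].[OH-])
Why: Saponification of the methyl ester at 0 °C, mild enough to avoid retro-Michael opening or Kornblum–DeLaMare fragmentation of the 1,2-dioxane.

**Compound list**

1 | methyl (S)-3-hydroxy-2-methylpropanoate | COC(=O)[C@@H](C)CO | starting material
2 | methyl (R)-3-iodo-2-methylpropanoate | COC(=O)[C@@H](C)CI | intermediate
3 | 2-bromopropene | C=C(C)Br | starting material
4 | [(2R)-3-methoxy-2-methyl-3-oxopropyl]zinc iodide | COC(=O)[C@@H](C)C[Zn]I | intermediate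
5 | methyl (S)-2,4-dimethylpent-4-enoate | COC(=O)[C@@H](C)CC(C)=C | intermediate
6 | (S)-2,4-dimethylpent-4-enal | O=C[C@@H](C)CC(C)=C | intermediate
7 | (2S)-4-hydroperoxy-4-methoxy-2-methylpentanal (epimers at C4) | O=C[C@@H](C)CC(C)(OC)OO | intermediate
8 | (4S)-6-methoxy-4,6-dimethyl-1,2-dioxan-3-ol (epimers at C3 and C6) | COC1(C)C[C@H](C)C(O)OO1 | intermediate
9 | tert-butyl{[(4S)-6-methoxy-4,6-dimethyl-1,2-dioxan-3-yl]oxy}dimethylsilane (epimers at C3 and C6) | COC1(C)C[C@H](C)C(O[Si](C)(C)C(C)(C)C)OO1 | intermediate
10 | methyl (S)-3-{[tert-butyl(dimethyl)silyl]oxy}-2-methylpropanoate | COC(=O)[C@@H](C)CO[Si](C)(C)C(C)(C)C | intermediate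
11 | methyl 2-(triphenyl-λ5-phosphanylidene)acetate | COC(=O)C=P(c1ccccc1)(c1ccccc1)c1ccccc1 | starting material
12 | (S)-3-{[tert-butyl(dimethyl)silyl]oxy}-2-methylpropanal | O=C[C@@H](C)CO[Si](C)(C)C(C)(C)C | intermediate
13 | methyl (2E,4R)-5-{[tert-butyl(dimethyl)silyl]oxy}-4-methylpent-2-enoate | COC(=O)/C=C/[C@@H](C)CO[Si](C)(C)C(C)(C)C | intermediate
14 | methyl (2E,4R)-5-hydroxy-4-methylpent-2-enoate | COC(=O)/C=C/[C@@H](C)CO | intermediate
15 | methyl (2E,4R)-5-iodo-4-methylpent-2-enoate | COC(=O)/C=C/[C@@H](C)CI | intermediate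
16 | [(2R,3E)-5-methoxy-2-methyl-5-oxopent-3-en-1-yl]zinc iodide | COC(=O)/C=C/[C@@H](C)C[Zn]I | intermediate
17 | [(2R,3E)-5-methoxy-2-methyl-5-oxopent-3-en-1-yl][(trimethylsilyl)methyl]zinc | COC(=O)/C=C/[C@@H](C)C[Zn]C[Si](C)(C)C | intermediate
18 | (5S)-6-{[tert-butyl(dimethyl)silyl]oxy}-3,5-dimethyl-5,6-dihydro-4H-1,2-dioxin-2-ium trifluoromethanesulfonate (epimers at C6) | CC1=[O+]OC(O[Si](C)(C)C(C)(C)C)[C@@H](C)C1.[O-]S(=O)(=O)C(F)(F)F | intermediate
19 | methyl (2E,4S)-5-[(3S,5S)-6-{[tert-butyl(dimethyl)silyl]oxy}-3,5-dimethyl-1,2-dioxan-3-yl]-4-methylpent-2-enoate (epimers at ring C6) | COC(=O)/C=C/[C@@H](C)C[C@@]1(C)C[C@H](C)C(O[Si](C)(C)C(C)(C)C)OO1 | intermediate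
20 | methyl (2E,4S,6S,8S)-6-hydroperoxy-4,6,8-trimethyl-9-oxonon-2-enoate | COC(=O)/C=C/[C@@H](C)C[C@](C)(OO)C[C@H](C)C=O | intermediate
21 | methyl 2-[(3R,4S,6S)-4,6-dimethyl-6-[(2S)-2-methyl-3-oxopropyl]-1,2-dioxan-3-yl]acetate | O=C[C@@H](C)C[C@]1(C)C[C@H](C)[C@@H](CC(=O)OC)OO1 | intermediate
22 | methyl 2-[(3R,4S,6R)-6-[(2S)-3-hydroxy-2-methylpropyl]-4,6-dimethyl-1,2-dioxan-3-yl]acetate | OC[C@@H](C)C[C@]1(C)C[C@H](C)[C@@H](CC(=O)OC)OO1 | intermediate
23 | methyl 2-[(3R,4S,6S)-6-[(2S)-3-iodo-2-methylpropyl]-4,6-dimethyl-1,2-dioxan-3-yl]acetate | IC[C@@H](C)C[C@]1(C)C[C@H](C)[C@@H](CC(=O)OC)OO1 | intermediate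
24 | allylbenzene | C=CCc1ccccc1 | starting material
25 | methacrolein (2-methylprop-2-enal) | C=C(C)C=O | starting material
26 | (2E)-2-methyl-4-phenylbut-2-enal | O=C/C(C)=C/Cc1ccccc1 | intermediate
27 | [(2E)-5,5-dibromo-3-methylpenta-2,4-dien-1-yl]benzene | BrC(Br)=C/C(C)=C/Cc1ccccc1 | intermediate
28 | [(3E)-3-methyl-5-phenylpent-3-en-1-yn-1-yl]lithium | [Li]C#C/C(C)=C/Cc1ccccc1 | intermediate
29 | [(2E)-3-methylhex-2-en-4-yn-1-yl]benzene | CC#C/C(C)=C/Cc1ccccc1 | intermediate
30 | chloridobis(cyclopentadienyl)[(2E,4E)-4-methyl-6-phenylhexa-2,4-dien-2-yl]zirconium (cyclopentadienyl rings drawn η1) | CC(=C\Cc1ccccc1)/C=C(\C)[Zr](Cl)(C1C=CC=C1)C1C=CC=C1 | intermediate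
31 | [(2E,4E)-5-iodo-3-methylhexa-2,4-dien-1-yl]benzene | CC(=C\Cc1ccccc1)/C=C(\C)I | intermediate
32 | methyl 2-[(3R,4S,6S)-6-[(2S)-3-(iodozincio)-2-methylpropyl]-4,6-dimethyl-1,2-dioxan-3-yl]acetate | I[Zn]C[C@@H](C)C[C@]1(C)C[C@H](C)[C@@H](CC(=O)OC)OO1 | intermediate
33 | methyl 2-[(3R,4S,6R)-4,6-dimethyl-6-[(2R,4E,6E)-2,4,6-trimethyl-8-phenylocta-4,6-dien-1-yl]-1,2-dioxan-3-yl]acetate | CC(=C\Cc1ccccc1)/C=C(\C)C[C@@H](C)C[C@]1(C)C[C@H](C)[C@@H](CC(=O)OC)OO1 | intermediate
34 | 2-[(3R,4S,6R)-4,6-dimethyl-6-[(2R,4E,6E)-2,4,6-trimethyl-8-phenylocta-4,6-dien-1-yl]-1,2-dioxan-3-yl]acetic acid | CC(=C\Cc1ccccc1)/C=C(\C)C[C@@H](C)C[C@]1(C)C[C@H](C)[C@@H](CC(=O)O)OO1 | target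

**Count and risks**

Total step count: 19. Longest linear sequence: 10 steps (steps 6–13, 18, 19 from compound 1; the sequence of steps 1–5, 11–13, 18, 19 is equally long).

Steps most likely to fail:

1. Step 11 (proposed new method). What may go wrong: transfer of a β-hydride or of the trimethylsilylmethyl ligand instead of the chiral alkyl group from zinc to the peroxycarbenium ion; attack of the zinc alkyl on the O–O bond; ionization at the ring C–O bond or at the silyl acetal carbon instead of loss of the methoxy group; oxidative fragmentation of the peroxy-hemiacetal anion, incomplete equilibration at C3 or epimerization of the α-methyl aldehyde during the base-induced peroxide transfer. Fallback with known reactions only, using the same hidden symmetry: it sets out from the alkylzinc iodide 16 (first stage of step 10, without the transmetalation). Two equivalents of 16 would be joined to 1,1-dibromoethene by a double Negishi coupling [Pd(P(t-Bu)3)2] to give the C2-symmetric dimethyl (2E,4S,8S,9E)-4,8-dimethyl-6-methylideneundeca-2,9-dienedioate F1. Mukaiyama–Isayama peroxidation [Co(acac)2, O2, Et3SiH] of the electron-rich 1,1-disubstituted alkene would give the tertiary silyl peroxide dimethyl (2E,4S,8S,9E)-4,6,8-trimethyl-6-[(triethylsilyl)peroxy]undeca-2,9-dienedioate F2, whose peroxide carbon is not a stereocentre because its two arms are identical. Desilylation and base-mediated 6-exo oxa-Michael addition onto either arm (Bu4NF, then Et3N in CF3CH2OH) would give methyl (2E,4S)-5-[(3R,5S,6R)-6-(2-methoxy-2-oxoethyl)-3,5-dimethyl-1,2-dioxan-3-yl]-4-methylpent-2-enoate F3 together with its epimer at the quaternary carbon; no control is expected here, so the two would have to be separated. Ozonolysis of the remaining enoate of F3 (O3, CH2Cl2, −78 °C; Me2S) would cut it down to aldehyde 21, where the route is rejoined.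

2. Step 18. What may go wrong: reductive cleavage of the O–O bond at the zinc surface, or attack of a transient carbon radical on the peroxide during insertion. Fallback: the polarity of the coupling would be reversed. Iodide 23 would serve as the electrophile and the alkenylzirconocene chloride 30 (from step 17, not quenched with iodine) as the nucleophile in a palladium-catalysed alkyl–alkenyl coupling [Pd(acac)2, LiBr, THF/NMP, 55 °C], which would give 33 directly; no organometallic derivative of the peroxide is then needed.

3. Step 17. What may go wrong: poor regioselectivity of the hydrozirconation across the internal alkyne, or reaction of the metal hydride with the conjugated alkene. Fallback: the trisubstituted alkene would be built on the gem-dibromide instead. Alkylzinc iodide 32 would be coupled with dibromodiene 27 in a trans-selective palladium-catalysed mono-alkylation [PdCl2(DPEphos)] to give the (Z)-alkenyl bromide methyl 2-[(3R,4S,6R)-6-[(2S,4Z,6E)-4-bromo-2,6-dimethyl-8-phenylocta-4,6-dien-1-yl]-4,6-dimethyl-1,2-dioxan-3-yl]acetate F4. The remaining bromide would then be replaced by methyl with retention [Me2Zn, Pd(P(t-Bu)3)2], which returns to 33; steps 16 and 17 would fall away.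

Further compounds
F1 | step 11 | dimethyl (2E,4S,8S,9E)-4,8-dimethyl-6-methylideneundeca-2,9-dienedioate | COC(=O)/C=C/[C@@H](C)CC(=C)C[C@H](C)/C=C/C(=O)OC
F2 | step 11 | dimethyl (2E,4S,8S,9E)-4,6,8-trimethyl-6-[(triethylsilyl)peroxy]undeca-2,9-dienedioate | COC(=O)/C=C/[C@@H](C)CC(C)(OO[Si](CC)(CC)CC)C[C@H](C)/C=C/C(=O)OC
F3 | step 11 | methyl (2E,4S)-5-[(3R,5S,6R)-6-(2-methoxy-2-oxoethyl)-3,5-dimethyl-1,2-dioxan-3-yl]-4-methylpent-2-enoate | COC(=O)/C=C/[C@@H](C)C[C@]1(C)C[C@H](C)[C@@H](CC(=O)OC)OO1
F0 | step 18 | none | none
F4 | step 17 | methyl 2-[(3R,4S,6R)-6-[(2S,4Z,6E)-4-bromo-2,6-dimethyl-8-phenylocta-4,6-dien-1-yl]-4,6-dimethyl-1,2-dioxan-3-yl]acetate | CC(=C\Cc1ccccc1)/C=C(\Br)C[C@@H](C)C[C@]1(C)C[C@H](C)[C@@H](CC(=O)OC)OO1
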